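**Retrosynthetic overview**

1. Target ⇐ silylene-masked α-methylene dialdehyde 24 (step 19): fluoride releases the diol, an oxa-Michael addition closes the oxepane, the resulting enolate oxygen adds to the second aldehyde to close the dihydropyran (last ring), and Ac2O caps the lactol and the free CH2OH. Enabling feature: in the dihydropyran the enol-ether carbon carries the CH2 that is bonded to the oxepane oxygen (O–CH2–C(=CH–O)), and the acetal carbon lies 1,5 to the enol-ether CH, so both heterocycles unzip to one 2-methylene-1,5-dialdehyde facing a cis CH2OH on the cyclopropane.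
2. 24 ⇐ 20: cycloheptane by an intramolecular Fráter–Seebach dianion alkylation in the SN2′ mode, forming the bond between the two ring-fusion carbons that the pyran and the carbocycle will share.
3. 20 ⇐ 14: all-cis cyclopropane by intramolecular cyclopropanation of the (Z)-allyl diazomalonate 13; the acceptor arm by Morita–Baylis–Hillman reaction and allylic bromination.
4. 13 ⇐ (S)-linalool (tertiary carbinol plus seven skeletal carbons), one carbon from the Ohira–Bestmann reagent, formaldehyde and methyl malonyl chloride.
5. Ring order: cyclopropane (step 10), cycloheptane (step 16), oxepane then dihydropyran (step 19).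

Key step: step 19

Remark: (S)-(+)-linalool of high enantiomeric purity is assumed to be purchasable; locants in the text follow secoaromadendrane numbering (C-2 acetal, C-3=C-4 enol ether, C-1/C-5 pyran–cycloheptane fusion, C-6/C-7 cyclopropane CH, C-10 carbinol, C-11 quaternary cyclopropane carbon, C-12 oxepane OCH2 on C-11, C-13 CH2OAc, C-15 oxepane CH2 on C-4).

Step 1
Reactants: 1 (S)-(+)-linalool
Product: 3 (3S)-3,7-dimethyloct-6-ene-1,3-diol, via B-alkyl-9-BBN adduct 2 (not isolated)
Conditions: 9-BBN (2.2 equiv), THF, 0 °C → rt; then NaOH, H2O2, 0 °C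
Reagents that add atoms: 9-borabicyclo[3.3.1]nonane, B1C2CCCC1CCC2 (boron only in 2); hydrogen peroxide, OO
Why: Brown hydroboration–oxidation: 9-BBN adds anti-Markovnikov to the monosubstituted vinyl group and leaves the trisubstituted alkene alone, and the chiral-pool carbinol centre (later C-10) is not involved.

Step 2
Reactants: 3 (3S)-3,7-dimethyloct-6-ene-1,3-diol
Product: 4 (3S)-3-hydroxy-3,7-dimethyloct-6-enoic acid
Conditions: TEMPO (cat.), PhI(OAc)2 (2.2 equiv), MeCN/H2O, rt
Reagents that add atoms: water, O
Why: Oxoammonium (TEMPO/PhI(OAc)2) oxidation takes the primary alcohol through the aldehyde hydrate to the acid while the tertiary alcohol and the alkene are inert.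

Step 3
Reactants: 4 (3S)-3-hydroxy-3,7-dimethyloct-6-enoic acid
Product: 5 tert-butyl (3S)-3-hydroxy-3,7-dimethyloct-6-enoate
Conditions: Cl3CC(=NH)OtBu, CH2Cl2/cyclohexane, rt
Reagents that add atoms: tert-butyl 2,2,2-trichloroacetimidate, CC(C)(C)OC(=N)C(Cl)(Cl)Cl
Why: Imidate esterification without acid catalyst gives the tert-butyl ester, chosen because it should survive LiBH4 in step 11 and later serves as the enolate donor.

Step 4
Reactants: 5 tert-butyl (3S)-3-hydroxy-3,7-dimethyloct-6-enoate
Product: 6 tert-butyl 2-[(2S)-5-hydroxy-2-methyloxolan-2-yl]acetate (lactol)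
Conditions: OsO4 (cat.), NaIO4, 2,6-lutidine, dioxane/H2O, rt
Reagents that add atoms: sodium periodate, [Na+].[O-]I(=O)(=O)=O
Why: Lemieux–Johnson cleavage of the only alkene releases acetone and the aldehyde, which rests as the five-membered lactol with the tertiary hydroxyl.

Step 5
Reactants: 6 tert-butyl 2-[(2S)-5-hydroxy-2-methyloxolan-2-yl]acetate
Product: 7 tert-butyl (3S)-3-hydroxy-3-methylhept-6-ynoate
Conditions: dimethyl (1-diazo-2-oxopropyl)phosphonate, K2CO3, MeOH, 0 °C → rt
Reagents that add atoms: Ohira–Bestmann reagent, COP(=O)(OC)C(=[N+]=[N-])C(C)=O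
Why: Seyferth–Gilbert homologation (Ohira–Bestmann variant) acts on the open-chain aldehyde tautomer under carbonate conditions that the tert-butyl β-hydroxy ester tolerates.

Step 6
Reactants: 7 tert-butyl (3S)-3-hydroxy-3-methylhept-6-ynoate
Product: 9 tert-butyl (3S)-3,8-dihydroxy-3-methyloct-6-ynoate, via bis-magnesium acetylide alkoxide 8 (not isolated)
Conditions: EtMgBr (2.3 equiv), THF, 0 → 40 °C; then (CH2O)n, 45 °C
Reagents that add atoms: ethylmagnesium bromide, CC[Mg]Br (magnesium and bromine only in 8); formaldehyde (as paraformaldehyde), C=O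
Why: Alkynyl Grignard formation (one equivalent is spent on the tertiary OH) and addition to formaldehyde gives the propargylic alcohol; the hindered tert-butyl ester should not react with the magnesium acetylide.

Step 7
Reactants: 9 tert-butyl (3S)-3,8-dihydroxy-3-methyloct-6-ynoate
Product: 10 tert-butyl (3S,6Z)-3,8-dihydroxy-3-methyloct-6-enoate
Conditions: H2 (1 atm), Pd/CaCO3 poisoned with Pb(OAc)2, quinoline, EtOAc, rt
Reagents that add atoms: none
Why: Semihydrogenation on poisoned palladium is a syn addition and gives the (Z)-allylic alcohol, whose geometry becomes the cis relation of the two cyclopropane CH substituents.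

Step 8
Reactants: 10 tert-butyl (3S,6Z)-3,8-dihydroxy-3-methyloct-6-enoate; 11 methyl malonyl chloride
Product: 12 (2Z,6S)-8-tert-butoxy-6-hydroxy-6-methyl-8-oxooct-2-en-1-yl methyl malonate
Conditions: pyridine, CH2Cl2, 0 °C
Reagents that add atoms: none
Why: O-acylation of the primary allylic alcohol by the acid chloride; the tertiary alcohol is too hindered to compete at 0 °C.

Step 9
Reactants: 12 (2Z,6S)-8-tert-butoxy-6-hydroxy-6-methyl-8-oxooct-2-en-1-yl methyl malonate
Product: 13 the corresponding methyl 2-diazomalonate
Conditions: 4-acetamidobenzenesulfonyl azide, Et3N, MeCN, 0 °C → rt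
Reagents that add atoms: 4-acetamidobenzenesulfonyl azide, CC(=O)Nc1ccc(cc1)S(=O)(=O)N=[N+]=[N-]
Why: Regitz diazo transfer to the activated malonate methylene.

Step 10
Reactants: 13 allyl methyl diazomalonate
Product: 14 methyl (1S,5R,6S)-6-[(3S)-5-tert-butoxy-3-hydroxy-3-methyl-5-oxopentyl]-2-oxo-3-oxabicyclo[3.1.0]hexane-1-carboxylate
Conditions: Cu(MeCN)4PF6 (5 mol%), tBu-BOX (6 mol%), CH2Cl2, 40 °C, syringe-pump addition
Reagents that add atoms: none
Why: Intramolecular carbenoid cyclopropanation is stereospecific: the five-membered lactone tether enforces cis fusion and the (Z)-alkene puts the side chain on the same face, so all cis relations at C-6, C-7 and C-11 are fixed, while the chiral copper–bis(oxazoline) catalyst selects the alkene face (ligand antipode chosen accordingly; because the substrate is already enantiopure, a wrong-face product is a separable diastereomer).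

Step 11
Reactants: 14 cyclopropane lactone ester
Product: 15 tert-butyl (3S)-3-hydroxy-3-methyl-5-[(1S,2R)-2,3,3-tris(hydroxymethyl)cyclopropyl]pentanoate
Conditions: LiBH4, THF/MeOH, 0 °C → rt
Reagents that add atoms: none
Why: LiBH4 reduces the lactone and the methyl ester to three primary alcohols but should leave the tert-butyl ester untouched.

Step 12
Reactants: 15 tetraol
Product: 16 spiro-silylene alcohol
Conditions: tBu2Si(OTf)2 (1.05 equiv), 2,6-lutidine, CH2Cl2, −20 °C
Reagents that add atoms: di-tert-butylsilyl bis(trifluoromethanesulfonate), CC(C)(C)[Si](OS(=O)(=O)C(F)(F)F)(OS(=O)(=O)C(F)(F)F)C(C)(C)C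
Why: The two geminal CH2OH groups form the six-membered cyclic silylene in preference to any larger ring, which leaves only the CH2OH on the ring CH free and keeps the future C-12 and C-13 oxygens equivalent until the key step.

Step 13
Reactants: 16 spiro-silylene alcohol
Product: 17 spiro-silylene cyclopropanecarbaldehyde
Conditions: Dess–Martin periodinane, NaHCO3, CH2Cl2, 0 °C → rt
Reagents that add atoms: none
Why: Buffered Dess–Martin oxidation of the remaining primary alcohol; the tertiary alcohol is inert and the cis-cyclopropane aldehyde should not epimerise.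

Step 14
Reactants: 17 spiro-silylene cyclopropanecarbaldehyde; 18 methyl acrylate
Product: 19 Morita–Baylis–Hillman adduct (carbinol epimers)
Conditions: DABCO (1 equiv), MeOH, rt, several days
Reagents that add atoms: none
Why: Morita–Baylis–Hillman reaction installs C-4, C-15 and C-3; the new carbinol centre is a mixture of no consequence because it is erased in step 15.

Step 15
Reactants: 19 Morita–Baylis–Hillman adduct
Product: 20 (Z)-2-(bromomethyl)enoate
Conditions: NBS, Me2S, CH2Cl2, −20 → 0 °C
Reagents that add atoms: N-bromosuccinimide, BrN1C(=O)CCC1=O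
Why: Corey–Kim-type bromination (bromodimethylsulfonium) proceeds with allylic transposition (SN2′) to the conjugated, thermodynamically preferred (Z)-2-(bromomethyl)enoate; the tertiary alcohol is too hindered to react.

Step 16
Reactants: 20 (Z)-2-(bromomethyl)enoate
Product: 22 bicyclo[5.1.0]octane diester, via dilithium dianion 21 (not isolated)
Conditions: LiN(iPr)2 (2.3 equiv), THF, −78 → −30 °C, inverse addition at high dilution; NH4Cl
Reagents that add atoms: lithium diisopropylamide, CC(C)N([Li])C(C)C (lithium only in 21)
Why: Fráter–Seebach dianion alkylation run in the SN2′ (conjugate addition–elimination) mode as a 7-exo-trig closure: the lithium alkoxide–enolate chelate should be attacked on its tether-bearing face (anti to the methyl group), putting the ester cis to the hydroxyl (C-1 relative to C-10), while the acceptor reacts through the bisected s-trans vinylcyclopropane conformer (vinylic H over the three-membered ring, enforced by A1,3 strain from CH2Br) on the face turned toward the tether, putting H-5 anti to H-6; loss of bromide leaves the α-methylene ester.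

Step 17
Reactants: 22 bicyclo[5.1.0]octane diester
Product: 23 bicyclic diol
Conditions: i-Bu2AlH (7 equiv), CH2Cl2, −78 → 0 °C; aq. potassium sodium tartrate
Reagents that add atoms: none
Why: i-Bu2AlH reduces the acrylate-type methyl ester in the 1,2-mode and, on warming, the tert-butyl ester, giving the two primary alcohols; silylene and tertiary alcohol should survive.

Step 18
Reactants: 23 bicyclic diol
Product: 24 silylene-protected α-methylene dialdehyde
Conditions: Dess–Martin periodinane (3 equiv), NaHCO3, CH2Cl2, 0 °C
Reagents that add atoms: none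
Why: Double Dess–Martin oxidation gives the α-methylene aldehyde and the β-hydroxy aldehyde under neutral buffered conditions that should avoid retro-aldol cleavage and epimerisation at C-1; the product is used at once.

Step 19
Reactants: 24 silylene-protected α-methylene dialdehyde
Product: 27 target CNP0250836.3, via triol dialdehyde 25 (not isolated), via lactol 26 (not isolated)
Conditions: Bu4NF (2.5 equiv), THF, −20 → 0 °C; then Ac2O, pyridine, DMAP (cat.), 0 °C → rt
Reagents that add atoms: acetic anhydride, CC(=O)OC(C)=O
Why: Fluoride strips the di-tert-butylsilylene, and of the two alkoxides released only the one cis to the ring substituents can reach the methylene terminus of the α-methylene aldehyde, so a 7-endo-trig oxa-Michael addition closes the oxepane and makes C-11 stereogenic by geometric selection between the two diastereotopic CH2O groups. The aldehyde enolate produced by that addition lies on the enol-ether side by construction, and its oxygen adds to the neighbouring cis formyl group in a 6-exo-trig closure that forms the dihydropyran lactol last; Ac2O then acetylates the lactol oxygen and the remaining primary hydroxyl, the tertiary alcohol being too hindered. The closest known reaction types are base-mediated intramolecular oxa-Michael additions to enals and the enol-hemiacetal closure of 1,5-dialdehydes familiar from iridoid lactols. The only new stereocentre besides C-11, the acetal carbon C-2, should take the configuration with the acetoxy group axial (anomeric effect) and anti to the C-1–C-10 bond, as in iridoid acetals, because the lactol anomers equilibrate before acylation. The step needs the primary alkoxide to outrun the tertiary one (which would give a bridged six-membered ether) and needs the β-hydroxy aldehyde to escape retro-aldol cleavage and C-1 epimerisation; low temperature, the higher nucleophilicity of the unhindered primary alkoxide and immediate intramolecular capture of the enolate are relied on for this.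

**Compound list**

1 | (S)-(+)-linalool, (3S)-3,7-dimethylocta-1,6-dien-3-ol | CC(C)=CCC[C@](C)(O)C=C | starting material
2 | B-[(3R)-3-hydroxy-3,7-dimethyloct-6-en-1-yl]-9-borabicyclo[3.3.1]nonane | CC(C)=CCC[C@](C)(O)CCB1C2CCCC1CCC2 | intermediate
3 | (3S)-3,7-dimethyloct-6-ene-1,3-diol | CC(C)=CCC[C@](C)(O)CCO | intermediate
4 | (3S)-3-hydroxy-3,7-dimethyloct-6-enoic acid | CC(C)=CCC[C@](C)(O)CC(=O)O | intermediate
5 | tert-butyl (3S)-3-hydroxy-3,7-dimethyloct-6-enoate | CC(C)=CCC[C@](C)(O)CC(=O)OC(C)(C)C | intermediate
6 | tert-butyl 2-[(2S)-5-hydroxy-2-methyloxolan-2-yl]acetate (lactol, both C-5 epimers; ring tautomer of the 6-oxo ester) | CC(C)(C)OC(=O)C[C@]1(C)CCC(O)O1 | intermediate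
7 | tert-butyl (3S)-3-hydroxy-3-methylhept-6-ynoate | CC(C)(C)OC(=O)C[C@@](C)(O)CCC#C | intermediate
8 | bis(bromomagnesium) alkoxide/acetylide of 7 | CC(C)(C)OC(=O)C[C@@](C)(O[Mg]Br)CCC#C[Mg]Br | intermediate
9 | tert-butyl (3S)-3,8-dihydroxy-3-methyloct-6-ynoate | CC(C)(C)OC(=O)C[C@@](C)(O)CCC#CCO | intermediate
10 | tert-butyl (3S,6Z)-3,8-dihydroxy-3-methyloct-6-enoate | CC(C)(C)OC(=O)C[C@@](C)(O)CC/C=C\CO | intermediate
11 | methyl malonyl chloride (methyl 3-chloro-3-oxopropanoate) | COC(=O)CC(=O)Cl | starting material
12 | (2Z,6S)-8-tert-butoxy-6-hydroxy-6-methyl-8-oxooct-2-en-1-yl methyl malonate | CC(C)(C)OC(=O)C[C@@](C)(O)CC/C=C\COC(=O)CC(=O)OC | intermediate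
13 | (2Z,6S)-8-tert-butoxy-6-hydroxy-6-methyl-8-oxooct-2-en-1-yl methyl 2-diazomalonate | CC(C)(C)OC(=O)C[C@@](C)(O)CC/C=C\COC(=O)C(=[N+]=[N-])C(=O)OC | intermediate
14 | methyl (1S,5R,6S)-6-[(3S)-5-tert-butoxy-3-hydroxy-3-methyl-5-oxopentyl]-2-oxo-3-oxabicyclo[3.1.0]hexane-1-carboxylate (side chain endo) | COC(=O)[C@@]1(C(=O)OC2)[C@H]2[C@@H]1CC[C@](C)(O)CC(=O)OC(C)(C)C | intermediate
15 | tert-butyl (3S)-3-hydroxy-3-methyl-5-[(1S,2R)-2,3,3-tris(hydroxymethyl)cyclopropyl]pentanoate (chain and ring-CH CH2OH cis) | OCC1(CO)[C@H](CO)[C@@H]1CC[C@](C)(O)CC(=O)OC(C)(C)C | intermediate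
16 | tert-butyl (3S)-5-[(1S,2R)-6,6-di-tert-butyl-2-(hydroxymethyl)-5,7-dioxa-6-silaspiro[2.5]octan-1-yl]-3-hydroxy-3-methylpentanoate | CC(C)(C)[Si]1(C(C)(C)C)OCC2(CO1)[C@H](CO)[C@@H]2CC[C@](C)(O)CC(=O)OC(C)(C)C | intermediate
17 | tert-butyl (3S)-5-[(1S,2R)-6,6-di-tert-butyl-2-formyl-5,7-dioxa-6-silaspiro[2.5]octan-1-yl]-3-hydroxy-3-methylpentanoate | CC(C)(C)[Si]1(C(C)(C)C)OCC2(CO1)[C@H](C=O)[C@@H]2CC[C@](C)(O)CC(=O)OC(C)(C)C | intermediate
18 | methyl acrylate | C=CC(=O)OC | starting material
19 | Morita–Baylis–Hillman adduct of 17: the 2-[1-hydroxy-2-(methoxycarbonyl)prop-2-en-1-yl] analogue (carbinol epimers, ring configuration as in 17) | CC(C)(C)[Si]1(C(C)(C)C)OCC2(CO1)[C@H](C(O)C(=C)C(=O)OC)[C@@H]2CC[C@](C)(O)CC(=O)OC(C)(C)C | intermediate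
20 | allylic bromide: the 2-[(1Z)-3-bromo-2-(methoxycarbonyl)prop-1-en-1-yl] analogue of 17 | CC(C)(C)[Si]1(C(C)(C)C)OCC2(CO1)[C@H](/C=C(\CBr)C(=O)OC)[C@@H]2CC[C@](C)(O)CC(=O)OC(C)(C)C | intermediate
21 | dilithium alkoxide/ester enolate of 20 | CC(C)(C)[Si]1(C(C)(C)C)OCC2(CO1)[C@H](/C=C(\CBr)C(=O)OC)[C@@H]2CC[C@](C)(O[Li])C=C(O[Li])OC(C)(C)C | intermediate
22 | silylene-protected bicyclo[5.1.0]octane diester: tert-butyl 4-hydroxy-2-[1-(methoxycarbonyl)ethenyl]-4-methyl-8,8-bis(oxymethyl)bicyclo[5.1.0]octane-3-carboxylate as its di-tert-butylsilylene (2-substituent trans to the cyclopropane, 3-ester cis to the 2-substituent, 4-OH cis to the 3-ester) | CC(C)(C)[Si]3(C(C)(C)C)OCC1(CO3)[C@@H]2[C@@H](C(=C)C(=O)OC)[C@@H](C(=O)OC(C)(C)C)[C@@](C)(O)CC[C@H]12 | intermediate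
23 | diol from 22: 3-(hydroxymethyl) and 2-[1-(hydroxymethyl)ethenyl], same configuration | CC(C)(C)[Si]3(C(C)(C)C)OCC1(CO3)[C@@H]2[C@@H](C(=C)CO)[C@@H](CO)[C@@](C)(O)CC[C@H]12 | intermediate
24 | dialdehyde from 23: 3-formyl and 2-(1-formylethenyl), same configuration | CC(C)(C)[Si]3(C(C)(C)C)OCC1(CO3)[C@@H]2[C@@H](C(=C)C=O)[C@@H](C=O)[C@@](C)(O)CC[C@H]12 | intermediate
25 | triol dialdehyde: 3-formyl-2-(1-formylethenyl)-4-hydroxy-8,8-bis(hydroxymethyl)-4-methylbicyclo[5.1.0]octane, same configuration | OCC1(CO)[C@@H]2[C@@H](C(=C)C=O)[C@@H](C=O)[C@@](C)(O)CC[C@H]12 | intermediate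
26 | lactol: the target without its two acetyl groups (C-2 hemiacetal anomers, C-13 OH free) | OC[C@@]12COCC3=COC(O)[C@@H]4[C@H]3[C@@H]1[C@@H]2CC[C@]4(C)O | intermediate
27 | CNP0250836.3 (C-2 acetal acetate, C-13 acetate, C-10 tertiary alcohol) | CC(=O)OC[C@@]12COCC3=CO[C@H](OC(C)=O)[C@@H]4[C@H]3[C@@H]1[C@@H]2CC[C@]4(C)O | target

**Step count and risks**

Total steps: 19. Longest linear sequence: 19 (fully linear from 1).

Steps most likely to fail:

1. Step 19. The free tetrabutylammonium alkoxides may trigger retro-aldol cleavage or C-1 epimerisation of the β-hydroxy aldehyde before ring closure, and the tertiary alkoxide may add to the enal in a competing six-membered closure. Fallback: uncouple deprotection from cyclisation and avoid strong base. From 24, HF·pyridine/pyridine (THF, 0 °C) removes the silylene and the triol dialdehyde 25 is isolated. Catalytic PMe3 in MeCN (phosphine-catalysed hydroalkoxylation of the enal, which should discriminate primary from tertiary hydroxyl) then closes oxepane and lactol, and lactol 26 is isolated; acetylation (Ac2O, pyridine, DMAP) follows as in the route. The fallback sets out from 24 and comes back at 26; it makes no compound outside the list (F0).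

2. Step 16. Attack of the amide base on the bromo-enoate, or intermolecular alkylation, may outrun the seven-membered closure. Fallback: replace the allylic bromide by a plain enoate and install the methylene afterwards. From 17, Horner–Wadsworth–Emmons reaction with trimethyl phosphonoacetate (NaH, THF) gives the (E)-enoate F1. LiN(iPr)2 (2.3 equiv, THF, −78 °C) then effects the same chelated dianion Michael cyclisation, and the resulting methyl ester enolate is trapped in the flask with Eschenmoser's salt to give the Mannich base F2. Quaternisation with MeI and elimination with DBU gives the α-methylene ester. The fallback sets out from 17, bypasses 19 and 20, and comes back at 22.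

3. Step 14. The amine-catalysed addition may stall at the hindered, doubly cis-flanked aldehyde, with slow epimerisation of the cyclopropane aldehyde meanwhile. Fallback: use a preformed vinyl-metal instead of amine catalysis. Hydroalumination of methyl propiolate with i-Bu2AlH/N-methylmorpholine N-oxide (THF, 0 °C) gives the α-aluminoacrylate, which adds to 17 at low temperature to give the same adduct. The fallback sets out from 17 and comes back at 19; it makes no compound outside the list (F0).

Further compounds
F0 | step 19 | none | none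
F1 | step 16 | (E)-enoate from 17: the 2-[(1E)-3-methoxy-3-oxoprop-1-en-1-yl] analogue of 17 | CC(C)(C)[Si]1(C(C)(C)C)OCC2(CO1)[C@H](/C=C/C(=O)OC)[C@@H]2CC[C@](C)(O)CC(=O)OC(C)(C)C
F2 | step 16 | Mannich base: analogue of 22 with CH(CH2NMe2)CO2Me in place of the 1-(methoxycarbonyl)ethenyl group (epimers at the new CH) | CC(C)(C)[Si]3(C(C)(C)C)OCC1(CO3)[C@@H]2[C@@H](C(CN(C)C)C(=O)OC)[C@@H](C(=O)OC(C)(C)C)[C@@](C)(O)CC[C@H]12
F0 | step 14 | none | none
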